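## The problem

Prostaglandin F1α (30) is a cyclopentane (C8–C12, prostanoid numbering throughout) with four contiguous stereocentres. The 9α- and 11α-hydroxyls are cis-1,3, the saturated C1–C7 acid chain on C8 is cis to O9, and the C13–C20 chain on C12 is trans to both of its neighbours. The fifth stereocentre, the allylic C15 carbinol, lies across the E-C13=C14 alkene and is too remote for the ring to control, so it needs a chiral reagent. Once C8, C9 and C11 are fixed, C12 is the thermodynamically preferred trans,trans position. It must nevertheless be made correctly and used at once, because the lower chain is attached through a β-oxygenated, epimerisable aldehyde that can eliminate. Other sensitive functions are the allylic alcohol, the lactol or acetal at C6, and a Wittig-derived C5=C6 alkene that must be saturated without touching C13=C14. The enabling feature is that, if C13 is counted into the ring, C8–C9–C10–C11–C12–C13 is a cyclohexane with oxygen on C9, C11 and C13 in a 1,3,5-all-cis array, which is hydrogenated phloroglucinol (1 → 2). A C12 amine trans to the C13 hydroxyl then lets C8 migrate from C13 to C12, which contracts the ring to C8–C12 and leaves C13 as the aldehyde. The real work is to hang C6–C7 from O9 onto C8, to place nitrogen on C12 between two oxygenated carbons on the correct face, to tell O11 from O13, and to do this as one enantiomer from a meso triol.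

## Retrosynthesis

**C5=C6.** Target 30 is simplified to its 11,15-bis(silyl) ether 29 and then to the Z-alkene 28; cutting C5=C6 gives lactol 26 and phosphonium salt 27. This cut keeps C6 at the aldehyde oxidation level that the route carries as an acetal from the beginning, whereas a cut at C6–C7 or C7–C8 would need a new activating group. The forward sequence must reduce C5=C6 in the presence of C13=C14, which is why O11 and O15 carry bulky silyl groups in 28.

**C13=C14 and C15.** Lactol 26 comes from methyl acetal 25, and 25 from enone 22 by reduction at C15 (23) and exchange of the O11 protecting group (24). Cutting C13=C14 of 22 gives aldehyde 20 and phosphonate 21. An olefination builds the E-alkene and the C15 carbonyl together and leaves C15 to a reagent-controlled reduction; a vinyl-metal or conjugate addition would need a pre-made chiral C13–C20 fragment. The forward reaction must not eliminate the β-benzoate or epimerise C12 of 20.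

**C8–C12 (key cut).** In 20 the C8–C12 bond is cut and C13 is put back between C8 and C12, giving cyclohexane 18 with NH2 on C12, OH on C13 and benzoate on O11. Against a cycloaddition or conjugate addition on a five-membered ring, this cut converts the four ring stereocentres of 20 into a chair cyclohexane in which every substituent except C7 is equatorial. It also exposes O9, O11 and O13 as the all-cis triol 2. The forward step must migrate C8 and not C10, and must invert C12.

**C12–N and C13–O.** Amine 18 is traced through benzoate 17 and alcohol 16 to the N-acyl aziridine 15 by cutting the C13–O bond. Aziridine 15 goes back through azido diol 13 to epoxy alcohol 12 and allylic alcohol 11. A direct nitrogen attack on C12 of 12 was rejected: the trans-diaxial rule and the inductive effect of the C11–O bond both send a nucleophile to C13. The aziridine relay turns that bias into an advantage, because the second opening, by oxygen, again goes to C13 and leaves nitrogen on C12. O13 is introduced already protected, so O11 can be benzoylated without competition.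

**C7–C8.** Allylic alcohol 11 is the methanolysis product of tricyclic acetal 10, which comes by dehydration from alcohol 9 (racemic form 8). Cutting C7–C8 of 8 gives cyclohexenyl mesylate 7. The acetal carbon C6, bound to O9 and O11, holds C7 over the C8=C13 alkene, so the bond forms on the face of O9 and the cis ring fusion is certain; an intermolecular alkylation at C8 would have neither regio- nor stereocontrol. Alcohol 8 is the first chiral compound with a handle, so the resolution is placed there. The forward step must put the positive charge on C13, not C8.

**C6/C7 from the oxygens.** Mesylate 7 derives from dimesylate 6, diol 5 and lactone acetal 4, the condensation product of triol 2 with glyoxylic acid 3; triol 2 is the all-cis hydrogenation product of 1. This removes every stereocentre. The forward reactions only require one molecule of 3 to engage all three syn-axial oxygens of 2.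

## Roads not taken

**Alternative 1:** The cut is through C8–C9 and C11–C12, assembling the ring from two molecules of succinaldehyde A1. A chiral secondary-amine catalyst effects an enantioselective cross-aldol, and an ammonium salt then drives the intramolecular aldol condensation and lactol closure to the bicyclic enal A2.
- Merits: C8 and C9 are set catalytically in one operation from a C4 commodity, with O9 and the C6 lactol already in place. A conjugate addition of the lower chain then sets C12, so the route to prostanoids is far shorter than the one chosen here.
- Weak points: oligomerisation of A1 limits the throughput of the key step. A pre-made enantiopure C13–C20 vinyl-metal fragment is needed. O11 must be introduced afterwards by oxidative cleavage of an enol ether and stereoselective reduction. For 30 the Wittig and the chemoselective hydrogenation remain.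
- Comparison: on step count and on catalytic asymmetry this alternative is clearly better. The chosen plan can only offer an achiral aromatic starting material, ring stereocentres fixed by rigid intermediates and stereospecific steps, and a lower chain built from the simple phosphonate 21 with C15 set late.

**Alternative 2:** The cut removes the C11–O bond and the C13=C14 alkene together, going back to a bicyclo[3.1.0]hexane in which C11 and C13 are joined. On formolysis the C14,C15 cyclic orthoformate ionises at C14, the cyclopropylcarbinyl cation opens across C11–C13, and formate enters at C11 from the α face to give bisformate A3.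
- Merits: O11, the E-alkene and the complete lower chain arrive in one step on a lactone that is ready for the upper chain. The route is convergent and avoids any nitrogen detour.
- Weak points: the cyclopropylcarbinyl cation has several exits (cyclobutyl products, allylic transposition of the formate). C15 depends on a diastereomerically pure C14,C15 glycol made earlier. The endgame to 30 is no shorter.
- Comparison: the alternative needs fewer steps after its key step. The chosen plan instead has a single geometrically enforced migration pathway in step 16 and a C15 centre set by a catalyst rather than inherited.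

**Alternative 3:** The cut is the C8–C9 bond. Hypochlorite oxidation of a C9 aldoxime gives a nitrile oxide that adds intramolecularly to the Z-C7=C8 alkene, closing the cyclopentane and a fused isoxazoline, A4.
- Merits: the saturated C1–C7 chain is already attached, so neither the Wittig reaction nor the selective hydrogenation is needed; for 30 specifically this is better than the chosen plan. The cycloaddition is stereospecific with respect to alkene geometry.
- Weak points: C11 and C12 must be built in an acyclic precursor and must then control the facial selectivity of the cycloaddition. The oxygen on C7 is superfluous and must be removed. The C9 carbonyl unmasked from the isoxazoline must be reduced to the 9α-alcohol. The lower chain still has to be built from the C13 ether.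
- Comparison: the chosen plan takes C8, C9 and C11 from one cis-hydrogenation instead of acyclic stereocontrol and carries no functionality that must later be deleted. It cannot match the way A4 delivers the saturated upper chain.

Key step: step 16

Assumptions:
- Prostanoid locants are used for all intermediates.
- In step 6 water is taken to add to C13 anti to the new C7–C8 bond (O13 trans to C7).
- Compounds 7 and 8 are racemates, drawn as the enantiomer carried on.
- The C6 methyl acetals and the lactol (11–26) are anomeric mixtures, with C6 left unspecified.

## Route

Step 1
Reactants: 1 phloroglucinol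
Product: 2 all-cis-cyclohexane-1,3,5-triol
Conditions: H2 (100 bar), 5 % Rh/Al2O3, EtOH, 80 °C
Reagents that add atoms: none
Why: Heterogeneous arene hydrogenation delivers all hydrogens from the catalyst face, so the three hydroxyls end all-cis (meso); this sets the cis relation of the future O9, O11 and O13.

Step 2
Reactants: 2 all-cis-cyclohexane-1,3,5-triol; 3 glyoxylic acid (monohydrate)
Product: 4 meso lactone acetal (C6 bridges O9 and O11 as a 1,3-dioxane, C7 carbonyl lactonised onto O13)
Conditions: TsOH·H2O (cat.), toluene–dioxane, reflux, water separator
Reagents that add atoms: none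
Why: Acid-catalysed acetalisation of the aldehyde with two syn-axial hydroxyls and lactonisation of the acid onto the third; only the all-cis triol can span both, and the two carbons of 3 become C6 and C7.

Step 3
Reactants: 4 meso lactone acetal
Product: 5 3-endo-(hydroxymethyl)-2,4-dioxabicyclo[3.3.1]nonan-7-endo-ol (C7 primary alcohol, C13 secondary alcohol)
Conditions: LiAlH4, THF, 0 → 20 °C; aqueous NaOH work-up
Reagents that add atoms: none
Why: Hydride reduction of the lactone to the diol; the acetal is inert to LiAlH4.

Step 4
Reactants: 5 diol
Product: 6 dimesylate (O7 and O13)
Conditions: MsCl (2.5 equiv), Et3N, CH2Cl2, 0 °C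
Reagents that add atoms: methanesulfonyl chloride CS(=O)(=O)Cl
Why: Sulfonylation of both hydroxyls through the sulfene, giving one leaving group for elimination and one for the carbon–carbon bond formation.

Step 5
Reactants: 6 dimesylate
Product: 7 racemic (2,4-dioxabicyclo[3.3.1]non-6-en-3-endo-yl)methyl methanesulfonate (C8=C13 alkene, C7 mesylate)
Conditions: KOtBu (1.1 equiv), DMSO–THF, 20 °C
Reagents that add atoms: none
Why: E2 elimination of the secondary mesylate, whose C13–O bond is antiperiplanar to the axial hydrogens on C8 and C12 in the chair–chair form, while the hindered primary mesylate β to the acetal reacts far more slowly; loss of H8 or H12 gives the two enantiomers, hence a racemate.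

Step 6
Reactants: 7 racemic alkenyl mesylate
Product: 8 racemic tricyclic alcohol (C7–C8 bond, C6 acetal on O9 and O11, C13–OH trans to C7)
Conditions: H2O–dioxane 1:1, KHCO3, 90 °C
Reagents that add atoms: water O
Why: Solvolysis with π-participation (π-route cation–olefin cyclisation): the endo CH2OMs group lies over the alkene, C8 attacks C7 in a 5-exo sense on the face of O9 and water captures C13 from the opposite face; charge goes to C13 rather than C8 because C8 is next to the oxygenated C9.

Step 7
Reactants: 8 racemic tricyclic alcohol
Product: 9 tricyclic alcohol as the single (13S) enantiomer (recovered unreacted)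
Conditions: immobilised Candida antarctica lipase B, vinyl acetate, t-BuOMe, 30 °C, stopped beyond half conversion; chromatography
Reagents that add atoms: none
Why: Lipase-catalysed kinetic resolution by transesterification; by the empirical size rule for secondary alcohols (branched C8 side large, C12 methylene medium) the 13R enantiomer should be acetylated and the wanted alcohol stay behind, which fixes the absolute configuration of C8, C9 and C11.

Step 8
Reactants: 9 (13S)-tricyclic alcohol
Product: 10 tricyclic alkene (C12=C13, C6 acetal on O9 and O11, C7–C8 bond)
Conditions: methyl N-(triethylammoniosulfonyl)carbamate (inner salt), toluene, 60 °C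
Reagents that add atoms: none
Why: Syn-elimination (Ei) of the derived sulfamate ester; a syn hydrogen is available on C12, whereas elimination towards C8 would place the alkene at a bridgehead of the cage.

Step 9
Reactants: 10 tricyclic alkene
Product: 11 2-methoxy-2,3,3a,6,7,7a-hexahydrobenzofuran-6-ol (cis ring fusion, O11–H cis to O9, C12=C13)
Conditions: HCl (0.05 M, from AcCl) in MeOH, 0 → 20 °C; NaHCO3
Reagents that add atoms: methanol CO
Why: Acid-catalysed acetal exchange: cleavage of C6–O11 gives the five-membered oxocarbenium ion on O9, which methanol traps; the strain of the boat-locked cage is released and O11 is freed as an allylic alcohol.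

Step 10
Reactants: 11 allylic alcohol
Product: 12 epoxy alcohol (C12–C13 epoxide cis to O11–H and O9)
Conditions: VO(acac)2 (2 mol %), t-BuOOH, CH2Cl2, 0 → 20 °C
Reagents that add atoms: tert-butyl hydroperoxide CC(C)(C)OO
Why: Hydroxyl-directed vanadium-catalysed epoxidation of a cyclic allylic alcohol delivers oxygen to the face of the C11 hydroxyl, overriding the steric preference for the other face.

Step 11
Reactants: 12 epoxy alcohol
Product: 13 azido diol (N3 on C13 trans to O12–H; O12–H and O11–H cis)
Conditions: NaN3, NH4Cl, MeOH–H2O 8:1, 70 °C
Reagents that add atoms: sodium azide [Na+].[N-]=[N+]=[N-]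
Why: SN2 opening anti to the epoxide oxygen; the trans-diaxial rule (chair with O9 and O11 equatorial) and the electron-withdrawing C11–O bond both direct azide to C13, and the minor regioisomer would mainly lead to the same aziridine in step 12.

Step 12
Reactants: 13 azido diol
Product: 15 N-benzyloxycarbonyl aziridine across C12–C13 on the face opposite to O11, via N–H aziridine 14 (not isolated)
Conditions: PPh3, MeCN, 80 °C; then CbzCl, Et3N, CH2Cl2, −20 °C
Reagents that add atoms: benzyl chloroformate O=C(Cl)OCc1ccccc1
Why: Staudinger reaction gives the iminophosphorane, which closes with inversion at the carbinol carbon C12 (trans-diaxial N and O) to the aziridine on the face opposite to the former epoxide; N-acylation, faster than O-acylation of the hindered C11 alcohol, activates the ring.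

Step 13
Reactants: 15 N-Cbz aziridine
Product: 16 benzyl ether carbamate (O13–Bn cis to O11–H and O9, C12–NHCbz trans to both neighbours)
Conditions: BnOH (5 equiv), BF3·OEt2 (0.3 equiv), CH2Cl2, −30 → 0 °C; then MeOH (excess), 0 °C; Et3N
Reagents that add atoms: benzyl alcohol OCc1ccccc1; methanol CO (only where the C6 acetal has exchanged)
Why: Lewis acid-promoted opening of an N-acyl aziridine by an alcohol with inversion; attack at C13, remote from the inductively deactivating C11–O bond, puts O13 on the face of O9 and O11 and leaves nitrogen on C12, and the methanol quench returns any exchanged C6 acetal to the methyl acetal.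

Step 14
Reactants: 16 benzyl ether carbamate
Product: 17 O11 benzoate of 16
Conditions: BzCl, pyridine, 4-(dimethylamino)pyridine (cat.), CH2Cl2, 0 → 20 °C
Reagents that add atoms: benzoyl chloride O=C(Cl)c1ccccc1
Why: Acylation of the only free hydroxyl; O13 is masked as the benzyl ether and nitrogen as the carbamate, so O11 and O13 are differentiated by construction.

Step 15
Reactants: 17 benzoate
Product: 18 C12-amino C13-hydroxy cyclohexane with O11 benzoate and cis-fused O9–C6 methyl acetal ring (handled as its acetic acid salt)
Conditions: H2 (1 atm), Pd(OH)2/C, AcOH (3 equiv), EtOAc, 20 °C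
Reagents that add atoms: none
Why: Hydrogenolysis removes the benzyl ether and the benzyl carbamate together; the acetic acid keeps the amine protonated so that O-to-N benzoyl migration cannot begin.

Step 16
Reactants: 18 amino alcohol benzoate
Product: 20 C13 aldehyde of the bicyclic lactol methyl ether with O11 benzoate, via C12 diazonium ion 19 (not isolated)
Conditions: NaNO2 (2 equiv), AcOH–H2O 1:1, 0 °C; cold extraction, used at once
Reagents that add atoms: none
Why: Nitrosation of the amine gives the C12 diazonium ion 19; in the chair that places O9, O11, N12 and O13 equatorial (C7 axial, as the cis ring fusion requires) the C12–N bond is antiperiplanar only to the ring bonds C13–C8 and C11–C10. As N2 leaves, C8 shifts from C13 to C12 while the C13 hydroxyl lone pair stabilises the migration origin, and proton loss gives the aldehyde. The closest known reaction type is the Tiffeneau–Demjanov-type deaminative semipinacol ring contraction of trans-2-aminocyclohexanols to cyclopentanecarbaldehydes. The five-membered ring C8–C12 closes by a 1,2-alkyl shift (ring contraction from six to five), not by an end-to-end cyclisation. The new stereocentre C12 is set by inversion at the carbon that loses nitrogen, controlled by the equatorial C12–N bond, while C8 migrates with retention, so the formyl group ends trans to C7 and to O11. The step needs C8 rather than C10 to migrate: the free C13 hydroxyl can support the shift, the O11 benzoate cannot, and C8 is the more substituted carbon. Epoxide formation and hydride shift are excluded because neither an oxygen nor a hydrogen is antiperiplanar to the leaving group in this chair.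

Step 17
Reactants: 20 aldehyde; 21 dimethyl (2-oxoheptyl)phosphonate
Product: 22 E-enone (C15 ketone, O11 benzoate, C6 methyl acetal)
Conditions: LiCl, i-Pr2NEt, MeCN, 0 → 20 °C
Reagents that add atoms: none
Why: Horner–Wadsworth–Emmons olefination under LiCl/amine conditions gives the E-enone and is mild enough to avoid β-elimination of benzoate and epimerisation at C12.

Step 18
Reactants: 22 enone
Product: 23 (15S)-allylic alcohol
Conditions: (R)-1-methyl-3,3-diphenyl-tetrahydropyrrolo[1,2-c][1,3,2]oxazaborole ((R)-Me-CBS, 0.2 equiv), catecholborane, toluene, −78 °C
Reagents that add atoms: none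
Why: CBS reduction; with the alkenyl group as the large substituent the (R)-catalyst delivers hydride to the face that gives the 15S carbinol, and the low temperature suppresses 1,4-reduction.

Step 19
Reactants: 23 (15S)-alcohol benzoate
Product: 24 11,15-diol methyl acetal
Conditions: K2CO3 (0.3 equiv), MeOH, 20 °C
Reagents that add atoms: none
Why: Base-catalysed transesterification removes the benzoate, whose role ended with steps 16 and 17.

Step 20
Reactants: 24 diol
Product: 25 11,15-bis(tert-butyldiphenylsilyl) ether
Conditions: t-BuPh2SiCl (2.5 equiv), imidazole, DMF, 40 °C
Reagents that add atoms: tert-butyl(chloro)diphenylsilane CC(C)(C)[Si](Cl)(c1ccccc1)c1ccccc1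
Why: Silylation of both secondary hydroxyls; these ethers survive aqueous acid and the ylide and shield C13=C14 in step 23.

Step 21
Reactants: 25 bis(silyl) methyl acetal
Product: 26 bis(silyl) lactol
Conditions: AcOH–THF–H2O 3:1:1, 45 °C
Reagents that add atoms: water O
Why: Mild acid hydrolysis of the 2-methoxytetrahydrofuran acetal; tert-butyldiphenylsilyl ethers are stable under these conditions.

Step 22
Reactants: 26 lactol; 27 (4-carboxybutyl)triphenylphosphonium bromide
Product: 28 prostaglandin F2α 11,15-bis(tert-butyldiphenylsilyl) ether (5Z,13E)
Conditions: KOtBu (2 equiv per 27), 27 (4 equiv), THF, 0 → 20 °C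
Reagents that add atoms: none
Why: Wittig reaction of the lactol through its hydroxy-aldehyde form with the non-stabilised ylide gives the Z-C5=C6 alkene and completes C1–C7.

Step 23
Reactants: 28 diene acid
Product: 29 prostaglandin F1α 11,15-bis(tert-butyldiphenylsilyl) ether
Conditions: H2 (1 atm), 5 % Pd/C, EtOAc, −20 °C, one equivalent of H2
Reagents that add atoms: none
Why: Heterogeneous hydrogenation at low temperature saturates the unhindered cis C5=C6 alkene, while the trans C13=C14 alkene is flanked by the silyloxy groups on C11 and C15 and reacts much more slowly.

Step 24
Reactants: 29 bis(silyl) ether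
Product: 30 prostaglandin F1α
Conditions: Bu4NF, THF, 20 → 40 °C; dilute HCl to pH 4
Reagents that add atoms: none
Why: Fluoride cleavage of both silyl ethers; no stereocentre is touched.

## Compound list

1 | phloroglucinol | Oc1cc(O)cc(O)c1 | starting material
2 | all-cis-cyclohexane-1,3,5-triol | O[C@H]1C[C@@H](O)C[C@@H](O)C1 | intermediate
3 | glyoxylic acid (used as monohydrate) | O=CC(=O)O | starting material
4 | meso lactone acetal: C6 acetal on O9 and O11, C7 lactone carbonyl on O13 | O=C1O[C@@H]2C[C@H]3C[C@@H](C2)O[C@@H]1O3 | intermediate
5 | 3-endo-(hydroxymethyl)-2,4-dioxabicyclo[3.3.1]nonan-7-endo-ol | OC[C@@H]1O[C@@H]2C[C@H](O)C[C@@H](C2)O1 | intermediate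
6 | dimesylate of 5 | CS(=O)(=O)OC[C@@H]1O[C@@H]2C[C@H](OS(C)(=O)=O)C[C@@H](C2)O1 | intermediate
7 | (2,4-dioxabicyclo[3.3.1]non-6-en-3-endo-yl)methyl methanesulfonate, racemic (enantiomer carried on is drawn) | CS(=O)(=O)OC[C@@H]1O[C@@H]2C=CC[C@@H](C2)O1 | intermediate
8 | tricyclic alcohol, racemic: C7–C8 bond, C6 acetal on O9 and O11, C13–OH trans to C7 | O[C@H]1C[C@H]2C[C@H]3[C@@H]1C[C@H](O3)O2 | intermediate
9 | tricyclic alcohol, single (13S) enantiomer | O[C@H]1C[C@H]2C[C@H]3[C@@H]1C[C@H](O3)O2 | intermediate
10 | tricyclic alkene (C12=C13) | C1=C[C@H]2C[C@H]3[C@@H]1C[C@H](O3)O2 | intermediate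
11 | cis-fused 2-methoxy-2,3,3a,6,7,7a-hexahydrobenzofuran-6-ol, O11–H cis to O9 | COC1C[C@@H]2C=C[C@H](O)C[C@@H]2O1 | intermediate
12 | C12–C13 epoxide of 11, cis to O11–H | COC1C[C@@H]2[C@@H]3O[C@@H]3[C@H](O)C[C@@H]2O1 | intermediate
13 | C13 azide, C12 and C11 diol (azide trans to O12) | COC1C[C@@H]2[C@@H](N=[N+]=[N-])[C@H](O)[C@H](O)C[C@@H]2O1 | intermediate
14 | N–H aziridine across C12–C13, trans to O11–H | COC1C[C@@H]2[C@H]3N[C@H]3[C@H](O)C[C@@H]2O1 | intermediate (not isolated)
15 | N-benzyloxycarbonyl aziridine | COC1C[C@@H]2[C@H]3N(C(=O)OCc4ccccc4)[C@H]3[C@H](O)C[C@@H]2O1 | intermediate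
16 | C13 benzyl ether, C12 NHCbz, C11 alcohol | COC1C[C@@H]2[C@H](OCc3ccccc3)[C@@H](NC(=O)OCc3ccccc3)[C@H](O)C[C@@H]2O1 | intermediate
17 | O11 benzoate of 16 | COC1C[C@@H]2[C@H](OCc3ccccc3)[C@@H](NC(=O)OCc3ccccc3)[C@H](OC(=O)c3ccccc3)C[C@@H]2O1 | intermediate
18 | C12-amino C13-hydroxy cyclohexane, O11 benzoate, cis-fused O9–C6 methyl acetal (acetic acid salt) | COC1C[C@@H]2[C@H](O)[C@@H](N)[C@H](OC(=O)c3ccccc3)C[C@@H]2O1 | intermediate
19 | C12 diazonium ion of 18 | COC1C[C@@H]2[C@H](O)[C@@H]([N+]#N)[C@H](OC(=O)c3ccccc3)C[C@@H]2O1 | intermediate (not isolated)
20 | 4-formyl-2-methoxyhexahydro-2H-cyclopenta[b]furan-5-yl benzoate (C13 aldehyde, O11 benzoate) | O=C[C@@H]1[C@H]2CC(OC)O[C@H]2C[C@H]1OC(=O)c1ccccc1 | intermediate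
21 | dimethyl (2-oxoheptyl)phosphonate | CCCCCC(=O)CP(=O)(OC)OC | starting material
22 | E-enone | CCCCCC(=O)/C=C/[C@@H]1[C@H]2CC(OC)O[C@H]2C[C@H]1OC(=O)c1ccccc1 | intermediate
23 | (15S)-allylic alcohol, O11 benzoate | CCCCC[C@H](O)/C=C/[C@@H]1[C@H]2CC(OC)O[C@H]2C[C@H]1OC(=O)c1ccccc1 | intermediate
24 | 11,15-diol methyl acetal | CCCCC[C@H](O)/C=C/[C@@H]1[C@H]2CC(OC)O[C@H]2C[C@H]1O | intermediate
25 | 11,15-bis(tert-butyldiphenylsilyl) ether methyl acetal | CCCCC[C@H](O[Si](c1ccccc1)(c1ccccc1)C(C)(C)C)/C=C/[C@@H]1[C@H]2CC(OC)O[C@H]2C[C@H]1O[Si](c1ccccc1)(c1ccccc1)C(C)(C)C | intermediate
26 | bis(silyl) lactol | CCCCC[C@H](O[Si](c1ccccc1)(c1ccccc1)C(C)(C)C)/C=C/[C@@H]1[C@H]2CC(O)O[C@H]2C[C@H]1O[Si](c1ccccc1)(c1ccccc1)C(C)(C)C | intermediate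
27 | (4-carboxybutyl)triphenylphosphonium bromide | [Br-].OC(=O)CCCC[P+](c1ccccc1)(c1ccccc1)c1ccccc1 | starting material
28 | prostaglandin F2α 11,15-bis(tert-butyldiphenylsilyl) ether | CCCCC[C@H](O[Si](c1ccccc1)(c1ccccc1)C(C)(C)C)/C=C/[C@@H]1[C@@H](C/C=C\CCCC(=O)O)[C@@H](O)C[C@H]1O[Si](c1ccccc1)(c1ccccc1)C(C)(C)C | intermediate
29 | prostaglandin F1α 11,15-bis(tert-butyldiphenylsilyl) ether | CCCCC[C@H](O[Si](c1ccccc1)(c1ccccc1)C(C)(C)C)/C=C/[C@@H]1[C@@H](CCCCCCC(=O)O)[C@@H](O)C[C@H]1O[Si](c1ccccc1)(c1ccccc1)C(C)(C)C | intermediate
30 | prostaglandin F1α | CCCCC[C@H](O)/C=C/[C@@H]1[C@@H](CCCCCCC(=O)O)[C@@H](O)C[C@H]1O | target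

## Step count and least certain steps

Total step count: 24. Longest linear sequence: 24 steps (1 → 30); compounds 3, 21 and 27 are bought.

**Step 16 (key step).**
- What may go wrong: the benzoyl group may shift from O11 to nitrogen before nitrosation if the amine is ever free-based, which removes the amine. The diazonium ion may be captured by solvent, or C10 may migrate, if the all-equatorial chair is not the reacting conformer. The C6 acetal may partly hydrolyse or exchange with the cis C13 hydroxyl in the aqueous acid, and the product may lose benzoic acid by β-elimination on standing.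
- Fallback: set out from 12 and replace nitrogen by bromine as the leaving group. Benzoylation gives the epoxy benzoate F1, which is cis to the epoxide and cannot participate. Warming F1 with MgBr2·OEt2 in toluene opens the epoxide anti to the bromohydrin magnesium alkoxide F2, which undergoes the known halohydrin (semipinacol) ring contraction of cyclohexene oxides to cyclopentanecarbaldehydes. The C–Br bond lies on the face opposite to O11, as the C–N bond does in 18, so the shift comes from the same face. Both regioisomeric bromohydrins contract to the same aldehyde (C8 shift or C11 shift), and the sequence comes back to the route at 20.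

**Step 6.**
- What may go wrong: the bridged cation may partition between capture at C13 (wanted) and capture at C8 with C7 bonded to C13 (a dioxa-adamantane skeleton). Elimination of the primary mesylate to a ketene acetal or plain hydrolysis without participation may compete, because the balance rests only on the inductive effect of C9–O.
- Fallback: set out from 7 and form C7–C8 by a Ueno–Stork-type radical cyclisation. Exchange of mesylate for iodide (NaI, butanone) gives the iodide F3. Bu3SnH under air generates the C7 radical, which closes 5-exo onto C8, and the C13 radical is trapped by dioxygen as the hydroperoxide F4. Reduction with PPh3 returns to the route at 8, as a mixture of C13 epimers of which the trans one enters step 7.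

**Step 13.**
- What may go wrong: attack at C12 through the other half-chair (the trans-diaxial rule then opposes the inductive preference), or scrambling of the C6 acetal by the Lewis acid.
- Fallback: set out from 15 and carry the regioisomer on instead of discarding it. The regioisomeric benzyl ether F7 (O12–Bn, C13–NHCbz) is benzoylated to F8 and hydrogenolysed to the amine F9, in which the C13 amine and C12 hydroxyl are again trans. Deamination as in step 16 then occurs with migration of C11 from C12 to C13 (inversion at C13) and gives the same aldehyde, rejoining the route at 20.

**Step 7.**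
- What may go wrong: insufficient discrimination of the enantiomers by the enzyme, because both flanks of C13 belong to a compact cage.
- Fallback: set out from 8 and resolve through covalent diastereomers. Esterification with (S)-2-methoxy-2-phenylacetic acid (carbodiimide) gives the esters F5 (from the wanted enantiomer) and F6 (from the other). They are separated by chromatography or crystallisation, and methanolysis of F5 (K2CO3, MeOH) comes back to the route at 9.

**Step 23.**
- What may go wrong: over-reduction of C13=C14 or hydrogenolysis of the allylic C15–O bond on the metal surface.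
- Fallback: set out from 28 and use a metal-free, concerted hydrogen transfer instead of surface catalysis. Diimide, generated from potassium azodicarboxylate and acetic acid, discriminates strongly in favour of the unhindered cis alkene and cannot cleave C–O bonds. It returns to the route at 29 without new compounds.

## Further compounds

F1 | step 16 | O11 benzoate of epoxy alcohol 12 | COC1C[C@@H]2[C@@H]3O[C@@H]3[C@H](OC(=O)c4ccccc4)C[C@@H]2O1
F2 | step 16 | bromohydrin (Br on C13 trans to O12, O11 benzoate; as magnesium alkoxide in the flask) | COC1C[C@@H]2[C@@H](Br)[C@H](O)[C@H](OC(=O)c3ccccc3)C[C@@H]2O1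
F3 | step 6 | (2,4-dioxabicyclo[3.3.1]non-6-en-3-endo-yl)methyl iodide, racemic | IC[C@@H]1O[C@@H]2C=CC[C@@H](C2)O1
F4 | step 6 | C13 hydroperoxide of the tricyclic skeleton of 8, racemic | OO[C@H]1C[C@H]2C[C@H]3[C@@H]1C[C@H](O3)O2
F5 | step 7 | (S)-2-methoxy-2-phenylacetate of 9 | CO[C@H](C(=O)O[C@H]1C[C@H]2C[C@H]3[C@@H]1C[C@H](O3)O2)c1ccccc1
F6 | step 7 | (S)-2-methoxy-2-phenylacetate of the enantiomer of 9 | CO[C@H](C(=O)O[C@@H]1C[C@@H]2C[C@@H]3[C@H]1C[C@@H](O3)O2)c1ccccc1
F7 | step 13 | regioisomer of 16: C12 benzyl ether, C13 NHCbz, C11 alcohol | COC1C[C@@H]2[C@@H](NC(=O)OCc3ccccc3)[C@H](OCc3ccccc3)[C@H](O)C[C@@H]2O1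
F8 | step 13 | O11 benzoate of F7 | COC1C[C@@H]2[C@@H](NC(=O)OCc3ccccc3)[C@H](OCc3ccccc3)[C@H](OC(=O)c3ccccc3)C[C@@H]2O1
F9 | step 13 | C13-amino C12-hydroxy regioisomer of 18 | COC1C[C@@H]2[C@@H](N)[C@H](O)[C@H](OC(=O)c3ccccc3)C[C@@H]2O1
F0 | step 23 | none | none
A1 | alternative 1 | succinaldehyde | O=CCCC=O
A2 | alternative 1 | (3aR,6aS)-2-hydroxy-3,3a,6,6a-tetrahydro-2H-cyclopenta[b]furan-5-carbaldehyde | O=CC1=C[C@H]2CC(O)O[C@H]2C1
A3 | alternative 2 | 11,15-bisformate of the bicyclic γ-lactone carrying the complete lower chain | CCCCC[C@H](OC=O)/C=C/[C@@H]1[C@H]2CC(=O)O[C@H]2C[C@H]1OC=O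
A4 | alternative 3 | fused cyclopentano-isoxazoline with C=N at C9, oxygen on C7, O11 triisopropylsilyl ether, C13 benzyl ether | COC(=O)CCCCC[C@H]1ON=C2C[C@@H](O[Si](C(C)C)(C(C)C)C(C)C)[C@H](COCc3ccccc3)[C@@H]12
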